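## Analysis of the target

The target 21 is a B-type procyanidin trimer, epicatechin 3-O-gallate-(4β→8)-epicatechin 3-O-gallate-(4β→8)-catechin. It consists of three flavan units, each with a phloroglucinol-type ring A, a catechol ring B and a pyran ring C, joined by two C4–C8 bonds (top C4 to middle C8, middle C4 to bottom C8). There are eight stereocentres. C2 and C3 of the top and middle units are those of (−)-epicatechin (2R,3R, 2,3-cis) and C2 and C3 of the bottom unit are those of (+)-catechin (2R,3S, 2,3-trans); the two remaining centres, C4 of the top and middle units, carry the next flavan on the β face, trans to the C3 ester oxygen and to the ring B aryl on C2. The molecule holds eighteen phenolic hydroxyls that autoxidise easily, two gallate esters that base can cleave, C2 centres that epimerise in base once the phenols are free, and two doubly benzylic interflavan bonds that acid can reopen. The difficulty lies in the two interflavan bonds: each is a Friedel–Crafts alkylation of an electron-rich ring A by a C4 cation, the product is as nucleophilic as the starting flavan, C6 competes with C8, and the sequence of three different units demands two ordered, one-to-one unions. The strategy rests on one structural feature: the only free aliphatic hydroxyl, O3–H on ring C of the bottom catechin, lies beside the gallate on O3 of the middle unit, whose para oxygen (O4) is a phenol. Both oxygens can therefore carry benzyl-type ethers, and an m-xylylene group between them spans the middle C4–bottom C8 bond, turns its formation into a ring closure, and is removed by the hydrogenolysis that frees the phenols.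

## Retrosynthetic reasoning

**21 from 20.** The last operation is a global hydrogenolysis. The bonds cut are seventeen O–benzyl bonds, the two benzylic C–O bonds of the bridge (gallate O4 and catechin O3), and a C8–Br bond on the top ring A. Keeping every protecting and auxiliary group of one cleavage type means the air-sensitive free polyphenol appears only once, at the end.

**20 from 14 and 18.** The top C4–middle C8 bond is cut second. Once the macrocycle 14 exists, bottom C8 is occupied and middle C8 is the only remaining position of the C8 type (between O1 and one benzyloxy group). The electrophile 18 carries its gallate, which shields the α face of C4, and a bromine on its own C8, so that it cannot alkylate itself. The forward reaction has to deliver β attack at top C4 and has to choose middle C8 over the two C6 positions.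

**14 from 12.** The middle C4–bottom C8 bond is cut inside the twenty-membered ring. This is the bond flanked by the two anchor oxygens, and opening it gives 12, in which C4 carries a 2-ethoxyethoxy leaving group and the catechin hangs from the gallate through the bridge. The gain is a strictly one-to-one union without excess nucleophile. The forward reaction has to ionise C4, attack from the β face, use C8 and not C6 of the catechin, and close the ring faster than chains grow.

**12 from 8 and 11.** The ester C–O bond at middle O3 is cut. This divides 12 into acid 8 (bottom unit, bridge and gallate) and alcohol 11 (activated middle unit). C4 of the middle unit must be oxidised before this union, because the catechin part of 8 has its own C4 methylene, which a benzylic oxidant would attack just as readily. The esterification has to be neutral, since the C4 ether of 11 is acid-labile.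

**11 from 10, and 10 from 9.** The C4–O bond is traced to a benzylic oxidation of 10 in the presence of the alcohol that becomes the leaving group. The four benzyl ethers of 10 come from the phenols of (−)-epicatechin 9, so C2 and C3 of the middle unit are taken from the chiral pool.

**8 from 7, 7 from 6, and 6 from 4 and 5.** The acid is unmasked from methyl ester 7, and the two flanking benzyl ethers of 7 are put on diol 6. The gallate O4–CH2 bond of 6 is cut to give benzylic bromide 4 and methyl gallate 5. This is the place to cut because the 4-OH of 5, para to the ester, is the most acidic of the three, so no separate differentiation of the gallate hydroxyls is needed.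

**4 from 2 and 3, and 2 from 1.** The catechin O3–CH2 bond is cut to give alcohol 2, whose only free hydroxyl is the one wanted, and the symmetrical dibromide 3, used in excess. Alcohol 2 is (+)-catechin 1 with its four phenols benzylated.

**18 from 16 and 17, 16 from 15, and 15 from 10.** The top electrophile is cut at its ester to give acid 17 and alcohol 16. Alcohol 16 comes from 10 by C8 bromination and then the same C4 oxidation as for 11. The top and middle units thus share 10.

## Alternatives that were turned down

**Alternative 1:** The middle ring C is built instead of taken from epicatechin. It is cut at C4–C4a and O1–C2, which returns the middle ring A to phloroglucinol A2 and the ring C carbons to the enal A1, (E)-3-(penta-O-benzylcatechin-8-yl)propenal, where the future interflavan bond is already an aryl–alkene bond at catechin C8. In the forward key step a diarylprolinol silyl ether turns A1 into an iminium ion, a ring carbon of A2 adds to its β-carbon, and an ortho hydroxyl closes on the aldehyde to give lactol A3.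
- For it: the bond to catechin C8 is fixed before any cation chemistry, the C4 configuration is set by the catalyst, and the union is one-to-one. On these points it is stronger than the chosen route, which relies on the inherent C8 preference and on substrate control.
- Against it: A3 has neither the ring B aryl on C2 nor the oxygen on C3, so two more stereocentres (2,3-cis, 3,4-trans) must be raised from a lactol. The phenols of the new ring A need protection, the gallate must be added, and the top unit must still be attached by the same cationic coupling as here.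
- Comparison: the middle unit alone would take more steps than the whole present sequence, while (−)-epicatechin 9 supplies that stereotriad ready-made. The chosen strategy gives up catalyst control at C4 for chiral-pool economy and a neighbouring-group effect.

**Alternative 2:** The middle ring A itself is disconnected. Four of its bonds (C4a–C5, C4a–C8a, C6–C7, C7–C8) are traced to a photochemical benzannulation of the Danheiser type. A diazo ketone on the carbon that becomes C4a undergoes Wolff rearrangement to a vinylketene; this adds to a tethered alkynyl ether whose oxygen is the future O1 and whose alkyne carbon bears the complete top unit. The cyclobutenone opens and recloses to a phenol, so rings A and C of the middle unit form together and the product is A4, the benzylated trimer with a free middle 7-OH.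
- For it: every substituent of the hexasubstituted ring A is placed by construction, so neither interflavan bond depends on C6/C8 selectivity, no cation is generated near finished interflavan bonds, and chain growth is impossible. On regiocontrol it is clearly stronger than the chosen route.
- Against it: the substrate must carry, on an open chain, the C2–C3–C4 stereotriad with ring B, the gallate and the whole bottom unit, an alkynyl ether of a secondary benzylic alcohol, and a diazo ketone next to an enol ether, all made de novo. The gallates and many benzyl ethers absorb where the Wolff step needs light.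
- Comparison: the step count would be several times that of the chosen route, which is short because it uses the natural monomers and accepts substrate-controlled regiochemistry.

**Alternative 3:** The top ring C is cut at C4–C4a. The top ring A is then a 3,5-bis(benzyloxy)phenyl ether on the C2 oxygen of an open chain, and C4 is a carbinol that already carries C8 of the middle unit. In the forward step a hard Lewis acid ionises the carbinol, the C3 gallate bridges the cation, and an ortho carbon of the aryl ether attacks from the opposite face, closing the six-membered ring to A5, perbenzylated epicatechin gallate-(4β→8)-epicatechin gallate.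
- For it: the top C4–middle C8 bond is regiochemically secure because it is made beforehand by carbonyl addition, the two ortho positions of the nucleophile are equivalent, and the closure is intramolecular. This is stronger than the second coupling of the chosen route (step 13).
- Against it: A5 is only the top–middle dimer and its middle C4 is a plain methylene. The middle–bottom bond would need a C4 oxidation on a dimer, where the doubly benzylic top C4–H competes. The top C2 and C3 centres must be made by asymmetric synthesis although 9 provides them, and the benzylic C2 aryl ether can itself ionise under the Lewis acid.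
- Comparison: it solves the easier interflavan bond at high cost and leaves open the one-to-one middle–bottom union, which is the bond the chosen strategy is built around.

Key step: step 9

Assumption: 3,4,5-tris(benzyloxy)benzoic acid 17 is a catalogue compound and is bought. α and β follow the flavan convention in which the ring B aryl of a 2R flavan is α.

## Route

Step 1
Reactants: 1 (+)-catechin
Product: 2 5,7,3′,4′-tetra-O-benzyl-(+)-catechin (2R,3S; free 3-OH)
Conditions: BnBr (4.4 equiv), K2CO3 (4.8 equiv), DMF, 0 °C to rt, Ar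
Reagents that add atoms: benzyl bromide, BrCc1ccccc1
Why: Williamson etherification; K2CO3 deprotonates the four phenols but not the secondary 3-OH, so benzylation should stop at the tetra-ether, and the mild temperature avoids base-induced C2 epimerisation.

Step 2
Reactants: 2 5,7,3′,4′-tetra-O-benzyl-(+)-catechin; 3 1,3-bis(bromomethyl)benzene
Product: 4 3-O-[3-(bromomethyl)benzyl]-5,7,3′,4′-tetra-O-benzyl-(+)-catechin
Conditions: NaH (1.3 equiv), THF/DMF, 0 °C; alkoxide added to 3 (5 equiv), 0 °C to rt
Reagents that add atoms: none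
Why: Williamson etherification of the only free hydroxyl with a benzylic bromide; inverse addition to a fivefold excess of the symmetrical dibromide should hold the reaction at mono-substitution, and C2 and C3 are not involved.

Step 3
Reactants: 4 3-O-[3-(bromomethyl)benzyl]-5,7,3′,4′-tetra-O-benzyl-(+)-catechin; 5 methyl gallate
Product: 6 methyl 3,5-dihydroxy-4-[(3-{[(5,7,3′,4′-tetra-O-benzyl-(+)-catechin-3-yl)oxy]methyl}benzyl)oxy]benzoate
Conditions: 5 (3 equiv), KHCO3 (1.2 equiv), KI (0.1 equiv), DMF, 40 °C, Ar
Reagents that add atoms: none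
Why: Regioselective Williamson etherification (SN2): the 4-OH of methyl gallate, para to the ester, is the most acidic, so a weak base in the presence of excess 5 should form the phenoxide there and the benzylic bromide should alkylate O4.

Step 4
Reactants: 6 methyl 3,5-dihydroxy-4-[(3-{[(5,7,3′,4′-tetra-O-benzyl-(+)-catechin-3-yl)oxy]methyl}benzyl)oxy]benzoate
Product: 7 methyl 3,5-bis(benzyloxy)-4-[(3-{[(5,7,3′,4′-tetra-O-benzyl-(+)-catechin-3-yl)oxy]methyl}benzyl)oxy]benzoate
Conditions: BnBr (3 equiv), K2CO3 (4 equiv), DMF, rt to 50 °C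
Reagents that add atoms: benzyl bromide, BrCc1ccccc1
Why: Williamson etherification of the two remaining, equivalent phenols; the methyl ester and all existing ethers are inert to K2CO3.

Step 5
Reactants: 7 methyl 3,5-bis(benzyloxy)-4-[(3-{[(5,7,3′,4′-tetra-O-benzyl-(+)-catechin-3-yl)oxy]methyl}benzyl)oxy]benzoate
Product: 8 3,5-bis(benzyloxy)-4-[(3-{[(5,7,3′,4′-tetra-O-benzyl-(+)-catechin-3-yl)oxy]methyl}benzyl)oxy]benzoic acid
Conditions: LiOH·H2O (6 equiv), THF/MeOH/H2O, 55 °C; then 1 M HCl to pH 3
Reagents that add atoms: lithium hydroxide, [Li+].[OH-]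
Why: Saponification by acyl–oxygen cleavage; benzyl ethers are stable to aqueous hydroxide, and with all phenols capped the flavan has no base-sensitive site.

Step 6
Reactants: 9 (−)-epicatechin
Product: 10 5,7,3′,4′-tetra-O-benzyl-(−)-epicatechin (2R,3R; free 3-OH)
Conditions: BnBr (4.4 equiv), K2CO3 (4.8 equiv), DMF, 0 °C to rt, Ar
Reagents that add atoms: benzyl bromide, BrCc1ccccc1
Why: Williamson etherification of the four phenols, as in step 1; the axial 3-OH is not deprotonated and the stereocentres are untouched.

Step 7
Reactants: 10 5,7,3′,4′-tetra-O-benzyl-(−)-epicatechin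
Product: 11 4β-(2-ethoxyethoxy)-5,7,3′,4′-tetra-O-benzyl-(−)-epicatechin (2,3-cis, 3,4-trans)
Conditions: DDQ (2 equiv), 2-ethoxyethanol (5 equiv), CH2Cl2, rt; DMAP work-up
Reagents that add atoms: 2-ethoxyethanol, CCOCCO
Why: DDQ benzylic oxidation: hydride abstraction at C4 gives a cation stabilised by the 5- and 7-benzyloxy groups, which the alcohol captures from the β face, anti to the C2 aryl and the C3 hydroxyl, so the new C4 centre should be 3,4-trans. The oxidation is done on the monomer because the catechin part of 8 has an equally oxidisable C4 methylene.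

Step 8
Reactants: 8 3,5-bis(benzyloxy)-4-[(3-{[(5,7,3′,4′-tetra-O-benzyl-(+)-catechin-3-yl)oxy]methyl}benzyl)oxy]benzoic acid; 11 4β-(2-ethoxyethoxy)-5,7,3′,4′-tetra-O-benzyl-(−)-epicatechin
Product: 12 4β-(2-ethoxyethoxy)-5,7,3′,4′-tetra-O-benzyl-(−)-epicatechin 3-O-{3,5-bis(benzyloxy)-4-[(3-{[(5,7,3′,4′-tetra-O-benzyl-(+)-catechin-3-yl)oxy]methyl}benzyl)oxy]benzoate}
Conditions: 11 (1.2 equiv), DCC (1.5 equiv), DMAP (0.5 equiv), CH2Cl2, rt
Reagents that add atoms: none
Why: Steglich esterification; the neutral carbodiimide/DMAP conditions should leave the acid-labile C4 ether intact, and O-acylation retains the configuration at C3.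

Step 9
Reactants: 12 4β-(2-ethoxyethoxy)-5,7,3′,4′-tetra-O-benzyl-(−)-epicatechin 3-O-{3,5-bis(benzyloxy)-4-[(3-{[(5,7,3′,4′-tetra-O-benzyl-(+)-catechin-3-yl)oxy]methyl}benzyl)oxy]benzoate}
Product: 14 m-xylylene-bridged macrocyclic dimer (benzylated epicatechin gallate-(4β→8)-catechin; gallate O4 tied to catechin O3; twenty-membered ring; middle C4 β), via C4 acyloxonium triflate 13 (not isolated)
Conditions: TMSOTf (0.3 equiv), 4 Å MS, CH2Cl2, −40 to −20 °C, syringe-pump addition of 12 (final 0.5 mM); Et3N quench
Reagents that add atoms: none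
Why: TMSOTf silylates the 2-ethoxyethoxy oxygen and C4 ionises to a cation delocalised into ring A; the carbonyl oxygen of the C3 gallate, held on the α face, closes on C4 (5-exo-trig) to the cis-fused 2-aryl-1,3-dioxolan-2-ylium ion 13. The catechin ring A delivered by the bridge then attacks C4 from the open β face through C8, loses a proton to rearomatise, and the proton returns the silyl group to the catalyst. The closest known reaction type is the Lewis-acid condensation of C4-alkoxyflavans with flavan nucleophiles (Friedel–Crafts alkylation), including its intramolecular form with the partners joined by a linker; the benzyl-ether bridge and the ring size are the new elements. The one ring closed in the product is the twenty-membered ring (middle C4, C3, ester O and C, four gallate carbons, O4, CH2, three arene carbons, CH2, catechin O3, C3, C4, C4a, C8a, C8), closed by macrocyclising C–C bond formation at high dilution. The new stereocentre, middle C4, is set trans to the C3 oxygen, because anti opening of the α-face acyloxonium and the intrinsic preference of epicatechin-type C4 cations for attack anti to the C2 aryl point the same way. Three selectivities are needed: β over α (acyloxonium plus substrate bias); C8 over C6 of the catechin, which lie equally far from the anchor and give the same ring size, so that the choice falls to the higher intrinsic reactivity of C8 in 5,7-dialkoxyflavans, C6 sitting between two benzyloxy groups; and ring closure over chain growth through the free C6 and C8 of the electrophilic unit, secured by slow addition at sub-millimolar concentration.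

Step 10
Reactants: 10 5,7,3′,4′-tetra-O-benzyl-(−)-epicatechin
Product: 15 8-bromo-5,7,3′,4′-tetra-O-benzyl-(−)-epicatechin
Conditions: NBS (1.0 equiv), CH2Cl2, −78 °C to rt
Reagents that add atoms: N-bromosuccinimide, O=C1CCC(=O)N1Br
Why: Electrophilic aromatic bromination; one equivalent of NBS at low temperature should monobrominate ring A at C8, the more accessible and more nucleophilic of its two free positions.

Step 11
Reactants: 15 8-bromo-5,7,3′,4′-tetra-O-benzyl-(−)-epicatechin
Product: 16 8-bromo-4β-(2-ethoxyethoxy)-5,7,3′,4′-tetra-O-benzyl-(−)-epicatechin (3,4-trans)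
Conditions: DDQ (2 equiv), 2-ethoxyethanol (5 equiv), CH2Cl2, rt; DMAP work-up
Reagents that add atoms: 2-ethoxyethanol, CCOCCO
Why: DDQ benzylic oxidation with alcohol capture, as in step 7; the bromine lowers the electron density of ring A only slightly, and β capture anti to the C2 aryl and C3 hydroxyl should again give the 3,4-trans ether.

Step 12
Reactants: 16 8-bromo-4β-(2-ethoxyethoxy)-5,7,3′,4′-tetra-O-benzyl-(−)-epicatechin; 17 3,4,5-tris(benzyloxy)benzoic acid
Product: 18 8-bromo-4β-(2-ethoxyethoxy)-5,7,3′,4′-tetra-O-benzyl-(−)-epicatechin 3-O-[3,4,5-tris(benzyloxy)benzoate]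
Conditions: 17 (2 equiv), DCC (2.2 equiv), DMAP (0.5 equiv), CH2Cl2, rt
Reagents that add atoms: none
Why: Steglich esterification under neutral conditions that keep the C4 ether and the aryl bromide; configuration at C3 is retained.

Step 13
Reactants: 14 m-xylylene-bridged macrocyclic dimer; 18 8-bromo-4β-(2-ethoxyethoxy)-5,7,3′,4′-tetra-O-benzyl-(−)-epicatechin 3-O-[3,4,5-tris(benzyloxy)benzoate]
Product: 20 protected bridged trimer (8-bromo benzylated epicatechin gallate-(4β→8)-macrocyclic dimer 14; top C4 β; attached at middle C8), via top-unit C4 acyloxonium triflate 19 (not isolated)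
Conditions: 14 (1.5 equiv), TMSOTf (0.2 equiv), 4 Å MS, CH2Cl2, −40 to −20 °C; Et3N quench
Reagents that add atoms: none
Why: Lewis-acid interflavan coupling (Friedel–Crafts alkylation): 18 ionises to the α-face acyloxonium 19, and middle C8, the only remaining C8-type position of 14, should attack from the β face, setting top C4 trans to its gallate. The bromine on C8 of 18 removes the most nucleophilic site of the electrophile, so it cannot couple with itself, and the excess of 14 limits further alkylation of the product.

Step 14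
Reactants: 20 protected bridged trimer
Product: 21 epicatechin 3-O-gallate-(4β→8)-epicatechin 3-O-gallate-(4β→8)-catechin (CNP0269915.2)
Conditions: H2 (1 atm), Pd(OH)2/C, Et3N (1.5 equiv), THF/MeOH/H2O, rt; filtration under Ar, Sephadex LH-20, lyophilisation
Reagents that add atoms: none
Why: Heterogeneous hydrogenolysis should cleave the seventeen benzyl ethers, both benzylic C–O bonds of the bridge (the aryl ether first, which opens the macrocycle, then the 3-methylbenzyl ether on catechin O3) and the aryl C–Br bond in one operation. Et3N takes up the HBr so that the acid-labile interflavan bonds are not exposed, and no stereocentre is touched.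

## Compound list

1 | (+)-catechin | O[C@H]1Cc2c(O)cc(O)cc2O[C@@H]1c1ccc(O)c(O)c1 | starting material
2 | 5,7,3′,4′-tetra-O-benzyl-(+)-catechin | O[C@H]1Cc2c(OCc9ccccc9)cc(OCc9ccccc9)cc2O[C@@H]1c1ccc(OCc9ccccc9)c(OCc9ccccc9)c1 | intermediate
3 | 1,3-bis(bromomethyl)benzene | BrCc1cccc(CBr)c1 | starting material
4 | 3-O-[3-(bromomethyl)benzyl]-5,7,3′,4′-tetra-O-benzyl-(+)-catechin | BrCc1cccc(CO[C@H]2Cc3c(OCc9ccccc9)cc(OCc9ccccc9)cc3O[C@@H]2c2ccc(OCc9ccccc9)c(OCc9ccccc9)c2)c1 | intermediate
5 | methyl gallate | COC(=O)c1cc(O)c(O)c(O)c1 | starting material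
6 | methyl 3,5-dihydroxy-4-[(3-{[(5,7,3′,4′-tetra-O-benzyl-(+)-catechin-3-yl)oxy]methyl}benzyl)oxy]benzoate | COC(=O)c1cc(O)c(OCc2cccc(CO[C@H]3Cc4c(OCc9ccccc9)cc(OCc9ccccc9)cc4O[C@@H]3c3ccc(OCc9ccccc9)c(OCc9ccccc9)c3)c2)c(O)c1 | intermediate
7 | methyl 3,5-bis(benzyloxy)-4-[(3-{[(5,7,3′,4′-tetra-O-benzyl-(+)-catechin-3-yl)oxy]methyl}benzyl)oxy]benzoate | COC(=O)c1cc(OCc9ccccc9)c(OCc2cccc(CO[C@H]3Cc4c(OCc9ccccc9)cc(OCc9ccccc9)cc4O[C@@H]3c3ccc(OCc9ccccc9)c(OCc9ccccc9)c3)c2)c(OCc9ccccc9)c1 | intermediate
8 | 3,5-bis(benzyloxy)-4-[(3-{[(5,7,3′,4′-tetra-O-benzyl-(+)-catechin-3-yl)oxy]methyl}benzyl)oxy]benzoic acid | OC(=O)c1cc(OCc9ccccc9)c(OCc2cccc(CO[C@H]3Cc4c(OCc9ccccc9)cc(OCc9ccccc9)cc4O[C@@H]3c3ccc(OCc9ccccc9)c(OCc9ccccc9)c3)c2)c(OCc9ccccc9)c1 | intermediate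
9 | (−)-epicatechin | O[C@@H]1Cc2c(O)cc(O)cc2O[C@@H]1c1ccc(O)c(O)c1 | starting material
10 | 5,7,3′,4′-tetra-O-benzyl-(−)-epicatechin | O[C@@H]1Cc2c(OCc9ccccc9)cc(OCc9ccccc9)cc2O[C@@H]1c1ccc(OCc9ccccc9)c(OCc9ccccc9)c1 | intermediate
11 | 4β-(2-ethoxyethoxy)-5,7,3′,4′-tetra-O-benzyl-(−)-epicatechin | O[C@@H]1[C@@H](OCCOCC)c2c(OCc9ccccc9)cc(OCc9ccccc9)cc2O[C@@H]1c1ccc(OCc9ccccc9)c(OCc9ccccc9)c1 | intermediate
12 | xylylene-bridged 4β-(2-ethoxyethoxy)epicatechin gallate and catechin, benzylated (key-step precursor) | O=C(O[C@@H]1[C@@H](OCCOCC)c2c(OCc9ccccc9)cc(OCc9ccccc9)cc2O[C@@H]1c1ccc(OCc9ccccc9)c(OCc9ccccc9)c1)c1cc(OCc9ccccc9)c(OCc5cccc(CO[C@H]6Cc7c(OCc9ccccc9)cc(OCc9ccccc9)cc7O[C@@H]6c6ccc(OCc9ccccc9)c(OCc9ccccc9)c6)c5)c(OCc9ccccc9)c1 | intermediate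
13 | C4 acyloxonium triflate of 12 (2-aryl-1,3-dioxolan-2-ylium ion cis-fused at C3–C4 on the α face) | C1(=[O+][C@@H]2c3c(OCc9ccccc9)cc(OCc9ccccc9)cc3O[C@H](c3ccc(OCc9ccccc9)c(OCc9ccccc9)c3)[C@@H]2O1)c1cc(OCc9ccccc9)c(OCc5cccc(CO[C@H]6Cc7c(OCc9ccccc9)cc(OCc9ccccc9)cc7O[C@@H]6c6ccc(OCc9ccccc9)c(OCc9ccccc9)c6)c5)c(OCc9ccccc9)c1.[O-]S(=O)(=O)C(F)(F)F | intermediate (not isolated)
14 | m-xylylene-bridged macrocyclic benzylated epicatechin gallate-(4β→8)-catechin (key-step product) | O=C(O[C@@H]1[C@@H](c2c(OCc9ccccc9)cc(OCc9ccccc9)c3c2O[C@H](c2ccc(OCc9ccccc9)c(OCc9ccccc9)c2)[C@@H](O%10)C3)c2c(OCc9ccccc9)cc(OCc9ccccc9)cc2O[C@@H]1c1ccc(OCc9ccccc9)c(OCc9ccccc9)c1)c1cc(OCc9ccccc9)c(OCc5cccc(C%10)c5)c(OCc9ccccc9)c1 | intermediate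
15 | 8-bromo-5,7,3′,4′-tetra-O-benzyl-(−)-epicatechin | O[C@@H]1Cc2c(OCc9ccccc9)cc(OCc9ccccc9)c(Br)c2O[C@@H]1c1ccc(OCc9ccccc9)c(OCc9ccccc9)c1 | intermediate
16 | 8-bromo-4β-(2-ethoxyethoxy)-5,7,3′,4′-tetra-O-benzyl-(−)-epicatechin | O[C@@H]1[C@@H](OCCOCC)c2c(OCc9ccccc9)cc(OCc9ccccc9)c(Br)c2O[C@@H]1c1ccc(OCc9ccccc9)c(OCc9ccccc9)c1 | intermediate
17 | 3,4,5-tris(benzyloxy)benzoic acid | OC(=O)c1cc(OCc9ccccc9)c(OCc9ccccc9)c(OCc9ccccc9)c1 | starting material
18 | 8-bromo-4β-(2-ethoxyethoxy)-5,7,3′,4′-tetra-O-benzyl-(−)-epicatechin 3-O-[3,4,5-tris(benzyloxy)benzoate] | O=C(O[C@@H]1[C@@H](OCCOCC)c2c(OCc9ccccc9)cc(OCc9ccccc9)c(Br)c2O[C@@H]1c1ccc(OCc9ccccc9)c(OCc9ccccc9)c1)c1cc(OCc9ccccc9)c(OCc9ccccc9)c(OCc9ccccc9)c1 | intermediate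
19 | C4 acyloxonium triflate of 18 | C1(=[O+][C@@H]2c3c(OCc9ccccc9)cc(OCc9ccccc9)c(Br)c3O[C@H](c3ccc(OCc9ccccc9)c(OCc9ccccc9)c3)[C@@H]2O1)c1cc(OCc9ccccc9)c(OCc9ccccc9)c(OCc9ccccc9)c1.[O-]S(=O)(=O)C(F)(F)F | intermediate (not isolated)
20 | protected bridged trimer (8-bromo, seventeen benzyl ethers, m-xylylene bridge) | O=C(O[C@@H]1[C@@H](c2c(OCc9ccccc9)cc(OCc9ccccc9)c3c2O[C@H](c2ccc(OCc9ccccc9)c(OCc9ccccc9)c2)[C@@H](O%10)C3)c2c(OCc9ccccc9)cc(OCc9ccccc9)c([C@H]3c4c(OCc9ccccc9)cc(OCc9ccccc9)c(Br)c4O[C@H](c4ccc(OCc9ccccc9)c(OCc9ccccc9)c4)[C@@H]3OC(=O)c3cc(OCc9ccccc9)c(OCc9ccccc9)c(OCc9ccccc9)c3)c2O[C@@H]1c1ccc(OCc9ccccc9)c(OCc9ccccc9)c1)c1cc(OCc9ccccc9)c(OCc5cccc(C%10)c5)c(OCc9ccccc9)c1 | intermediate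
21 | epicatechin 3-O-gallate-(4β→8)-epicatechin 3-O-gallate-(4β→8)-catechin (CNP0269915.2) | O=C(O[C@@H]1[C@@H](c2c(O)cc(O)c3c2O[C@H](c2ccc(O)c(O)c2)[C@@H](O)C3)c2c(O)cc(O)c([C@H]3c4c(O)cc(O)cc4O[C@H](c4ccc(O)c(O)c4)[C@@H]3OC(=O)c3cc(O)c(O)c(O)c3)c2O[C@@H]1c1ccc(O)c(O)c1)c1cc(O)c(O)c(O)c1 | target

## Step count and risk

Total step count: 14. Longest linear sequence: 9 steps (steps 1, 2, 3, 4, 5, 8, 9, 13, 14).

**Step 9 (key step).**
- What may go wrong: the bridge is anchored on the α-face gallate and may be unable to bring the catechin ring A over the β face of C4 without strain. Ring closure would then be slow compared with chain growth through the free C6 and C8 of a second molecule, with loss of the C3 proton to a flav-3-ene, or with closure through catechin C6, which gives the same ring size.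
- Fallback (intermolecular union with excess nucleophile): it sets out from 11, 17 and 2. Steglich esterification of 11 with 17 gives 4β-(2-ethoxyethoxy)-5,7,3′,4′-tetra-O-benzylepicatechin 3-O-[3,4,5-tris(benzyloxy)benzoate] F1. TMSOTf-promoted coupling of F1 with a four- to fivefold excess of 2 in CH2Cl2 at −78 to −40 °C gives the unbridged benzylated epicatechin gallate-(4β→8)-catechin F2, and the excess of 2 is recovered. F2 is coupled with 18 as in step 13 to the unbridged 8-bromo protected trimer F3, and hydrogenolysis as in step 14 comes back to the route at 21.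

**Step 13.**
- What may go wrong: the acyloxonium-stabilised, bulky cation from 18 may react slowly at middle C8 of the macrocycle. Leakage to the C6 positions, further alkylation of the product, and acid-induced reopening of the existing interflavan bond would then gain ground.
- Fallback (smaller electrophile, late acylation): it sets out from 16 and 14. The free-hydroxyl electrophile 16 is coupled with excess 14 under TMSOTf in CH2Cl2 at −78 to −40 °C, where attack anti to the C2 aryl and the 3-OH should again give the β bond, affording the bridged protected trimer with a free top 3-OH F4. Steglich esterification of this single free hydroxyl with 17 comes back to the route at 20.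

**Step 3.**
- What may go wrong: loss of regiocontrol, meaning alkylation at a meta hydroxyl or twofold alkylation of one gallate by the valuable bromide.
- Fallback (selective replacement of the para acetate): it sets out from 5 and 4. Peracetylation of 5 (Ac2O, pyridine) gives methyl 3,4,5-triacetoxybenzoate F5. Heating F5 with 4, K2CO3 and KI in acetone should replace only the para acetate, whose phenoxide is the best leaving group, giving methyl 3,5-diacetoxy-4-[(3-{[(5,7,3′,4′-tetra-O-benzyl-(+)-catechin-3-yl)oxy]methyl}benzyl)oxy]benzoate F6. K2CO3 in MeOH removes the two acetates and comes back to the route at 6.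

**Step 14.**
- What may go wrong: incomplete hydrogenolysis through bromide poisoning of the catalyst or slow cleavage of the congested bridge ether, and, during a prolonged reaction, amine-induced C2 epimerisation or oxidation of the free polyphenol.
- Fallback (bromine removed separately): it sets out from 20. Radical hydrodebromination with Bu3SnH and AIBN in toluene at 90 °C gives the bromine-free protected bridged trimer F7. Hydrogenolysis of F7 over Pd(OH)2/C in THF/MeOH/H2O without amine comes back to the route at 21.

## Further compounds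

F1 | step 9 | 4β-(2-ethoxyethoxy)-5,7,3′,4′-tetra-O-benzylepicatechin 3-O-[3,4,5-tris(benzyloxy)benzoate] | O=C(O[C@@H]1[C@@H](OCCOCC)c2c(OCc9ccccc9)cc(OCc9ccccc9)cc2O[C@@H]1c1ccc(OCc9ccccc9)c(OCc9ccccc9)c1)c1cc(OCc9ccccc9)c(OCc9ccccc9)c(OCc9ccccc9)c1
F2 | step 9 | unbridged benzylated epicatechin gallate-(4β→8)-catechin (free catechin 3-OH) | O=C(O[C@@H]1[C@@H](c2c(OCc9ccccc9)cc(OCc9ccccc9)c3c2O[C@H](c2ccc(OCc9ccccc9)c(OCc9ccccc9)c2)[C@@H](O)C3)c2c(OCc9ccccc9)cc(OCc9ccccc9)cc2O[C@@H]1c1ccc(OCc9ccccc9)c(OCc9ccccc9)c1)c1cc(OCc9ccccc9)c(OCc9ccccc9)c(OCc9ccccc9)c1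
F3 | step 9 | unbridged 8-bromo protected trimer (eighteen benzyl ethers, free catechin 3-OH) | O=C(O[C@@H]1[C@@H](c2c(OCc9ccccc9)cc(OCc9ccccc9)c3c2O[C@H](c2ccc(OCc9ccccc9)c(OCc9ccccc9)c2)[C@@H](O)C3)c2c(OCc9ccccc9)cc(OCc9ccccc9)c([C@H]3c4c(OCc9ccccc9)cc(OCc9ccccc9)c(Br)c4O[C@H](c4ccc(OCc9ccccc9)c(OCc9ccccc9)c4)[C@@H]3OC(=O)c3cc(OCc9ccccc9)c(OCc9ccccc9)c(OCc9ccccc9)c3)c2O[C@@H]1c1ccc(OCc9ccccc9)c(OCc9ccccc9)c1)c1cc(OCc9ccccc9)c(OCc9ccccc9)c(OCc9ccccc9)c1
F4 | step 13 | bridged protected trimer with free top 3-OH | O=C(O[C@@H]1[C@@H](c2c(OCc9ccccc9)cc(OCc9ccccc9)c3c2O[C@H](c2ccc(OCc9ccccc9)c(OCc9ccccc9)c2)[C@@H](O%10)C3)c2c(OCc9ccccc9)cc(OCc9ccccc9)c([C@H]3c4c(OCc9ccccc9)cc(OCc9ccccc9)c(Br)c4O[C@H](c4ccc(OCc9ccccc9)c(OCc9ccccc9)c4)[C@@H]3O)c2O[C@@H]1c1ccc(OCc9ccccc9)c(OCc9ccccc9)c1)c1cc(OCc9ccccc9)c(OCc5cccc(C%10)c5)c(OCc9ccccc9)c1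
F5 | step 3 | methyl 3,4,5-triacetoxybenzoate | COC(=O)c1cc(OC(C)=O)c(OC(C)=O)c(OC(C)=O)c1
F6 | step 3 | methyl 3,5-diacetoxy-4-[(3-{[(5,7,3′,4′-tetra-O-benzyl-(+)-catechin-3-yl)oxy]methyl}benzyl)oxy]benzoate | COC(=O)c1cc(OC(C)=O)c(OCc2cccc(CO[C@H]3Cc4c(OCc9ccccc9)cc(OCc9ccccc9)cc4O[C@@H]3c3ccc(OCc9ccccc9)c(OCc9ccccc9)c3)c2)c(OC(C)=O)c1
F7 | step 14 | bromine-free protected bridged trimer | O=C(O[C@@H]1[C@@H](c2c(OCc9ccccc9)cc(OCc9ccccc9)c3c2O[C@H](c2ccc(OCc9ccccc9)c(OCc9ccccc9)c2)[C@@H](O%10)C3)c2c(OCc9ccccc9)cc(OCc9ccccc9)c([C@H]3c4c(OCc9ccccc9)cc(OCc9ccccc9)cc4O[C@H](c4ccc(OCc9ccccc9)c(OCc9ccccc9)c4)[C@@H]3OC(=O)c3cc(OCc9ccccc9)c(OCc9ccccc9)c(OCc9ccccc9)c3)c2O[C@@H]1c1ccc(OCc9ccccc9)c(OCc9ccccc9)c1)c1cc(OCc9ccccc9)c(OCc5cccc(C%10)c5)c(OCc9ccccc9)c1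
A1 | alternative 1 | (E)-3-(penta-O-benzylcatechin-8-yl)propenal | O=C/C=C/c1c(OCc9ccccc9)cc(OCc9ccccc9)c2c1O[C@H](c1ccc(OCc9ccccc9)c(OCc9ccccc9)c1)[C@@H](OCc9ccccc9)C2
A2 | alternative 1 | phloroglucinol | Oc1cc(O)cc(O)c1
A3 | alternative 1 | 4-(penta-O-benzylcatechin-8-yl)-5,7-dihydroxychroman-2-ol (C2 epimers) | OC1C[C@@H](c2c(OCc9ccccc9)cc(OCc9ccccc9)c3c2O[C@H](c2ccc(OCc9ccccc9)c(OCc9ccccc9)c2)[C@@H](OCc9ccccc9)C3)c2c(O)cc(O)cc2O1
A4 | alternative 2 | benzylated trimer with free middle C7 hydroxyl | O=C(O[C@@H]1[C@@H](c2c(OCc9ccccc9)cc(OCc9ccccc9)c3c2O[C@H](c2ccc(OCc9ccccc9)c(OCc9ccccc9)c2)[C@@H](OCc9ccccc9)C3)c2c(OCc9ccccc9)cc(O)c([C@H]3c4c(OCc9ccccc9)cc(OCc9ccccc9)cc4O[C@H](c4ccc(OCc9ccccc9)c(OCc9ccccc9)c4)[C@@H]3OC(=O)c3cc(OCc9ccccc9)c(OCc9ccccc9)c(OCc9ccccc9)c3)c2O[C@@H]1c1ccc(OCc9ccccc9)c(OCc9ccccc9)c1)c1cc(OCc9ccccc9)c(OCc9ccccc9)c(OCc9ccccc9)c1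
A5 | alternative 3 | perbenzylated epicatechin gallate-(4β→8)-epicatechin gallate | O=C(O[C@@H]1Cc2c(OCc9ccccc9)cc(OCc9ccccc9)c([C@H]3c4c(OCc9ccccc9)cc(OCc9ccccc9)cc4O[C@H](c4ccc(OCc9ccccc9)c(OCc9ccccc9)c4)[C@@H]3OC(=O)c3cc(OCc9ccccc9)c(OCc9ccccc9)c(OCc9ccccc9)c3)c2O[C@@H]1c1ccc(OCc9ccccc9)c(OCc9ccccc9)c1)c1cc(OCc9ccccc9)c(OCc9ccccc9)c(OCc9ccccc9)c1
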